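**Assumption:** compounds 1, 2, 4, 9, 10 and (+)-sparteine are treated as commercially available (4 is otherwise one step from ethanol and diisopropylcarbamoyl chloride). The route is designed on paper and has not been run.

## Retrosynthetic overview

1. Target 17 ⇐ global O-debenzylation ⇐ 16 ⇐ B-alkyl Suzuki–Miyaura coupling forming the C7'–C1' (CH2–aryl) bond between primary alkyl boronate 8 and the fully elaborated aryl bromide 15.
2. 8 ⇐ Matteson CH2 insertion ⇐ two iterative, reagent-controlled lithiation–borylation homologations (each inserts one CH(CH3); C8 first, then C8') ⇐ benzylboronate 3 ⇐ aryllithium from 1 + BrCH2Bpin. This replaces the usual auxiliary-alkylation or Stobbe route to the dimethylbutane core.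
3. 15 ⇐ chelation-controlled ketone reduction (sets C7'') ⇐ Weinreb ketone synthesis ⇐ Mitsunobu inversion of ethyl (S)-lactate by 4-bromo-2,6-dimethoxyphenol (sets C8'').
4. No ring is constructed; all three arenes are bought. Ring A (guaiacyl) enters in step 1, rings B and C are joined in steps 5–7, and the A–B union is step 9.

Abbreviations: Ar = 4-(benzyloxy)-3-methoxyphenyl; Bpin = 4,4,5,5-tetramethyl-1,3,2-dioxaborolan-2-yl; Cb = C(O)N(iPr)2.

## Route

**Step 1**
Reactants: 1, 1-(benzyloxy)-4-bromo-2-methoxybenzene; 2, 2-(bromomethyl)-4,4,5,5-tetramethyl-1,3,2-dioxaborolane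
Product: 3, 2-[4-(benzyloxy)-3-methoxybenzyl]-4,4,5,5-tetramethyl-1,3,2-dioxaborolane (ArCH2Bpin)
Conditions: n-BuLi, THF, −78 °C; then 2, −78 °C → rt
Reagents that add atoms: 2, (bromomethyl)boronic acid pinacol ester, BrCB1OC(C)(C)C(C)(C)O1
Why: Br/Li exchange gives ArLi, which adds to boron, and the aryl group then undergoes a 1,2-metallate shift expelling bromide (Matteson-type homologation of a halomethylboronate).

**Step 2**
Reactants: 3, ArCH2Bpin; 4, ethyl N,N-diisopropylcarbamate
Product: 5, 2-[(2S)-1-(4-(benzyloxy)-3-methoxyphenyl)propan-2-yl]-4,4,5,5-tetramethyl-1,3,2-dioxaborolane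
Conditions: 4, s-BuLi, (+)-sparteine, Et2O, −78 °C, 5 h; then 3, −78 °C, 1 h; then MgBr2·OEt2, reflux, 16 h
Reagents that add atoms: 4, ethyl N,N-diisopropylcarbamate, CCOC(=O)N(C(C)C)C(C)C (delivers CH–CH3)
Why: Hoppe–Aggarwal lithiation–borylation: (+)-sparteine-directed deprotonation gives the (R)-α-lithiated carbamate, which is borylated with retention, and the benzyl group then migrates anti to OCb (inversion at carbon), setting C8 as the (S)-boronic ester under reagent control.

**Step 3**
Reactants: 5, the (S)-secondary boronic ester; 4, ethyl N,N-diisopropylcarbamate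
Product: 6, 2-[(2S,3S)-4-(4-(benzyloxy)-3-methoxyphenyl)-3-methylbutan-2-yl]-4,4,5,5-tetramethyl-1,3,2-dioxaborolane (erythro/meso-type methyl diad)
Conditions: 4, s-BuLi, (+)-sparteine, Et2O, −78 °C, 5 h; then 5, −78 °C, 2 h; then MgBr2·OEt2, reflux, 16 h
Reagents that add atoms: 4, ethyl N,N-diisopropylcarbamate, CCOC(=O)N(C(C)C)C(C)C (delivers CH–CH3)
Why: Second lithiation–borylation with the same carbenoid enantiomer: the secondary alkyl group migrates with retention and the new carbon (C8') is set by the reagent with inversion at the carbenoid carbon, which gives the erythro (anti in zig-zag) diad; the two-fold reagent control also upgrades the ee of the major diastereomer (Horeau effect).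

**Step 4**
Reactants: 6, the (2S,3S)-secondary boronic ester; 7, bromochloromethane
Product: 8, 2-[(2R,3S)-4-(4-(benzyloxy)-3-methoxyphenyl)-2,3-dimethylbutyl]-4,4,5,5-tetramethyl-1,3,2-dioxaborolane
Conditions: BrCH2Cl, n-BuLi, Et2O/THF, −78 °C → rt
Reagents that add atoms: 7, bromochloromethane, ClCBr (delivers CH2)
Why: Matteson homologation: LiCH2Cl generated in situ forms the boronate, and stereoretentive 1,2-migration of the secondary alkyl group inserts C7' without touching C8 or C8' (the C8' descriptor changes to R only through CIP priorities).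

**Step 5**
Reactants: 9, 4-bromo-2,6-dimethoxyphenol; 10, ethyl (S)-lactate
Product: 11, ethyl (2R)-2-(4-bromo-2,6-dimethoxyphenoxy)propanoate
Conditions: PPh3, DIAD, THF, 0 °C → rt
Reagents that add atoms: 10, ethyl (S)-lactate, CCOC(=O)[C@H](C)O
Why: Mitsunobu etherification proceeds by SN2 with clean inversion at the lactate carbon, setting C8'' as R from the cheap (S) chiral pool.

**Step 6**
Reactants: 11, the (R)-aryloxypropanoate; 12, N,O-dimethylhydroxylamine hydrochloride
Product: 13, (2R)-2-(4-bromo-2,6-dimethoxyphenoxy)-N-methoxy-N-methylpropanamide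
Conditions: MeNH(OMe)·HCl, AlMe3, CH2Cl2, 0 °C → rt
Reagents that add atoms: 12, N,O-dimethylhydroxylamine hydrochloride, CNOC.Cl
Why: Weinreb aminolysis through the dimethylaluminium amide is non-basic enough to leave the α-aryloxy stereocentre and the aryl bromide untouched.

**Step 7**
Reactants: 13, the Weinreb amide; 1, 1-(benzyloxy)-4-bromo-2-methoxybenzene (as its Grignard reagent)
Product: 14, (2R)-1-[4-(benzyloxy)-3-methoxyphenyl]-2-(4-bromo-2,6-dimethoxyphenoxy)propan-1-one
Conditions: 1, Mg, THF (→ ArMgBr); then 13, THF, 0 °C; cold aq NH4Cl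
Reagents that add atoms: [4-(benzyloxy)-3-methoxyphenyl]magnesium bromide (from 1), COc1cc([Mg]Br)ccc1OCc1ccccc1
Why: Weinreb ketone synthesis: the chelated tetrahedral intermediate prevents over-addition and enolisation, and an aryl Grignard (unlike ArLi) does not exchange with the substrate's aryl bromide, so C8'' is preserved.

**Step 8**
Reactants: 14, the (R)-α-aryloxy ketone
Product: 15, (1S,2R)-1-[4-(benzyloxy)-3-methoxyphenyl]-2-(4-bromo-2,6-dimethoxyphenoxy)propan-1-ol (erythro)
Conditions: Zn(BH4)2, Et2O, −20 → 0 °C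
Reagents that add atoms: none
Why: Cram-chelate-controlled reduction: Zn bridges the carbonyl and aryloxy oxygens and hydride attacks from the face bearing the C8'' hydrogen, giving the erythro (anti) alcohol and setting C7'' as S.

**Step 9**
Reactants: 8, the primary alkyl boronate; 15, the erythro aryl bromide
Product: 16, (1S,2R)-1-[4-(benzyloxy)-3-methoxyphenyl]-2-{4-[(2R,3S)-4-(4-(benzyloxy)-3-methoxyphenyl)-2,3-dimethylbutyl]-2,6-dimethoxyphenoxy}propan-1-ol
Conditions: Pd(OAc)2 (5 mol %), RuPhos (10 mol %), KOH, THF/H2O (10:1), 70 °C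
Reagents that add atoms: none (both partners are the listed reactants)
Why: B-alkyl Suzuki–Miyaura coupling of a primary alkyl pinacol boronate with an unhindered aryl bromide; a bulky biarylphosphine favours reductive elimination over β-hydride elimination, the free secondary alcohol and the aryl ether tolerate aqueous KOH, and no stereocentre is involved.

**Step 10**
Reactants: 16, the bis-benzyl ether
Product: 17, (7''S,8S,8'R,8''R)-4,4''-dihydroxy-3,3',3'',5'-tetramethoxy-4',8''-oxy-8,8'-sesquineolignan-7''-ol (target)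
Conditions: H2 (1 atm), 10 % Pd/C, EtOAc/EtOH, rt, stopped at full conversion
Reagents that add atoms: none
Why: Hydrogenolysis of aryl benzyl ethers is much faster than C–O cleavage of the secondary benzylic alcohol or the alkyl aryl ether under neutral conditions, so both phenols are released without loss of the C7'' hydroxyl.

## Compound list

1 | 1-(benzyloxy)-4-bromo-2-methoxybenzene | COc1cc(Br)ccc1OCc1ccccc1 | starting material
2 | 2-(bromomethyl)-4,4,5,5-tetramethyl-1,3,2-dioxaborolane | BrCB1OC(C)(C)C(C)(C)O1 | starting material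
3 | 2-[4-(benzyloxy)-3-methoxybenzyl]-4,4,5,5-tetramethyl-1,3,2-dioxaborolane | COc1cc(CB2OC(C)(C)C(C)(C)O2)ccc1OCc1ccccc1 | intermediate
4 | ethyl N,N-diisopropylcarbamate | CCOC(=O)N(C(C)C)C(C)C | starting material
5 | 2-[(2S)-1-(4-(benzyloxy)-3-methoxyphenyl)propan-2-yl]-4,4,5,5-tetramethyl-1,3,2-dioxaborolane | COc1cc(C[C@H](C)B2OC(C)(C)C(C)(C)O2)ccc1OCc1ccccc1 | intermediate
6 | 2-[(2S,3S)-4-(4-(benzyloxy)-3-methoxyphenyl)-3-methylbutan-2-yl]-4,4,5,5-tetramethyl-1,3,2-dioxaborolane | COc1cc(C[C@H](C)[C@H](C)B2OC(C)(C)C(C)(C)O2)ccc1OCc1ccccc1 | intermediate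
7 | bromochloromethane | ClCBr | starting material
8 | 2-[(2R,3S)-4-(4-(benzyloxy)-3-methoxyphenyl)-2,3-dimethylbutyl]-4,4,5,5-tetramethyl-1,3,2-dioxaborolane | COc1cc(C[C@H](C)[C@H](C)CB2OC(C)(C)C(C)(C)O2)ccc1OCc1ccccc1 | intermediate
9 | 4-bromo-2,6-dimethoxyphenol | COc1cc(Br)cc(OC)c1O | starting material
10 | ethyl (S)-lactate | CCOC(=O)[C@H](C)O | starting material
11 | ethyl (2R)-2-(4-bromo-2,6-dimethoxyphenoxy)propanoate | CCOC(=O)[C@@H](C)Oc1c(OC)cc(Br)cc1OC | intermediate
12 | N,O-dimethylhydroxylamine hydrochloride | CNOC.Cl | starting material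
13 | (2R)-2-(4-bromo-2,6-dimethoxyphenoxy)-N-methoxy-N-methylpropanamide | CON(C)C(=O)[C@@H](C)Oc1c(OC)cc(Br)cc1OC | intermediate
14 | (2R)-1-[4-(benzyloxy)-3-methoxyphenyl]-2-(4-bromo-2,6-dimethoxyphenoxy)propan-1-one | COc1cc(C(=O)[C@@H](C)Oc2c(OC)cc(Br)cc2OC)ccc1OCc1ccccc1 | intermediate
15 | (1S,2R)-1-[4-(benzyloxy)-3-methoxyphenyl]-2-(4-bromo-2,6-dimethoxyphenoxy)propan-1-ol | COc1cc(Br)cc(OC)c1O[C@H](C)[C@@H](O)c1ccc(OCc2ccccc2)c(OC)c1 | intermediate
16 | (1S,2R)-1-[4-(benzyloxy)-3-methoxyphenyl]-2-{4-[(2R,3S)-4-(4-(benzyloxy)-3-methoxyphenyl)-2,3-dimethylbutyl]-2,6-dimethoxyphenoxy}propan-1-ol | COc1cc(C[C@H](C)[C@H](C)Cc2cc(OC)c(O[C@H](C)[C@@H](O)c3ccc(OCc4ccccc4)c(OC)c3)c(OC)c2)ccc1OCc1ccccc1 | intermediate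
17 | (+)-(7''S,8S,8'R,8''R)-4,4''-dihydroxy-3,3',3'',5'-tetramethoxy-4',8''-oxy-8,8'-sesquineolignan-7''-ol | COc1cc(C[C@H](C)[C@H](C)Cc2cc(OC)c(O[C@H](C)[C@@H](O)c3ccc(O)c(OC)c3)c(OC)c2)ccc1O | target

## Summary

Total step count: 10.
Longest linear sequence: 6 steps (1 → 3 → 5 → 6 → 8 → 16 → 17; the branch 9 → 11 → 13 → 14 → 15 → 16 → 17 is also 6).

Three steps most likely to fail:

1. **Step 3, second lithiation–borylation on the hindered secondary boronic ester.** Risks are slow or reversible ate-complex formation and eroded dr. Fallback: abandon iterative homologation for the diad and desymmetrise cis-2,3-dimethylsuccinic anhydride (from commercial meso-2,3-dimethylsuccinic acid) by cinchona-alkaloid-mediated methanolysis. Selective reduction gives the cis-3,4-dimethylbutyrolactone; DIBAL then ArMgBr and benzylic hydrogenolysis give ArCH2CH(Me)CH(Me)CH2OH, which is carried on as the iodide.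

2. **Step 9, sp3–sp2 Suzuki coupling of a β-branched alkyl-Bpin with an electron-rich aryl bromide carrying a free OH.** Risks are slow transmetalation, protodeboronation and β-hydride elimination. Fallback: switch nucleophile class. Oxidise 8 (NaBO3) to the primary alcohol, convert to the iodide (I2, PPh3, imidazole), insert Zn, and run a Negishi coupling (Pd/SPhos) with the O-TBS ether of 15, followed by TBAF.

3. **Step 8, chelation-controlled reduction.** The 2,6-dimethoxyaryloxy oxygen is a weak, hindered donor, so the erythro:threo ratio may be modest. Fallback: replace substrate control by catalyst control with (S)-Me-CBS/BH3 on 14 (aryl as the large group predicts 7''S). If threo material still forms, invert C7'' by Mitsunobu esterification (p-nitrobenzoic acid) and hydrolysis.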